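Readings and results are simulated for substances that don't exist; the scatter is artificial.

43.5 is the number to watch here. The conversion asked about, divided by the charge of free catalyst as a fraction of the charge of starting material (0.460 %), gives the round count (turnover number): the turnovers each catalyst unit must make to reach that conversion.

in all of them: starting material 0.050 M; free catalyst 0.23 mM
- red: second substrate 0.025 M; the very flask that is asked about, followed so far
- flask: second substrate 0.0250 M

red run (percent of the starting material charged)

| time / h | target / % | starting material / % |
|---|---|---|
| 0.417 | 1.2 | 99.1 |
| 1.00 | 2.5 | 97.6 |
| 2.00 | 4.8 | 94.8 |
| 5.00 | 12.4 | 87.4 |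

(each reading ± 0.3 percentage points)

1. factor on the rate of making target when 20 % of the starting material are converted if second substrate is charged twice over
2. factor on the rate when 20 % of the starting material are converted if free catalyst is charged at 2.5 mM instead

- the earlier runs were read with a standard deviation of 0.3 percentage points
- no earlier run changes the charge of free catalyst; that part of a forecast is a guess
- no earlier run changes the charge of second substrate; that part of a forecast is a guess

In the red run, target climbs at 0.0250 h⁻¹ as a fraction of the charge up to 1.00 h, and at 0.0253 h⁻¹ from 2.00 h to 5.00 h. Within the scatter of the readings, the line therefore stays straight through 27.0 rounds, and extended, it gives the asked conversion at about 8.00 h.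

At 2.5 mM, the catalyst charge grows by a factor 10.9, while the round count drops to 4.00. If each round carries a small risk of losing catalyst, the rate gains slightly beyond 10.9, and this reckoning commits to that. The round count contains no second substrate, so one number can't serve there, and a factor near 1 is a guess from the straight line.

The forecast gives 1.08 on second substrate and 10 on free catalyst, below this reckoning on catalyst, holding that “Saturation implies rate proportional to catalyst”.

The flask gives 0.626 on second substrate and 13.0 on free catalyst.

    starting material + free catalyst ⇌ catalyst intermediate A (K = 1500 M⁻¹, k = 4.90 M⁻¹ min⁻¹)
    catalyst intermediate A → free catalyst + target (k = 0.450 min⁻¹)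
    second substrate + free catalyst ⇌ catalyst intermediate B (K = 110 M⁻¹, k = 27.0 M⁻¹ min⁻¹)
    catalyst intermediate B → free catalyst + second product (k = 0.440 min⁻¹)
    second substrate + catalyst intermediate A → spent catalyst (k = 0.110 M⁻¹ min⁻¹)

Doubling second substrate slows the flask, which the round count can't show. The catalyst factor 13.0 is larger than 10.9, and at 2.5 mM the asked conversion takes 4.00 rounds of each catalyst unit instead of 43.5. In the asked flask, spent catalyst stands at 13.3 % at 5.00 h, after 27.5 rounds counted in target. With the step from second substrate and catalyst intermediate A to spent catalyst taken out of that flask, the apparent order in free catalyst at the asked conversion goes from 1.2 to 1.0.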